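**Plan**

- Kazinol K is an achiral 1,3-diarylpropane. The last cut removes two aryl acetates. The key cut opens two C–C bonds that each sit next to an aryl oxygen. One is the bond from ring A C5 to the quaternary allyl carbon, ortho to the C4 hydroxyl. The other is the chromene C4a–C4 bond, whose ring B carbon is ortho to the pyran oxygen; the O1–C2 bond opens with it.
- This leads back to bis-ether 22, with a prenyl ether on ring A O4 and a 1,1-dimethylpropargyl ether on ring B. Further cuts are the two O-alkyl bonds, the ring B aryl–prenyl bond (Stille), the benzylic carbonyl of a dihydrochalcone, the ring A C1–acyl bond (Friedel–Crafts) and the acid side chain (aldehyde plus Meldrum's acid).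
- Forward order: arylpropanoic acid, then acylation of resorcinol, then a tosylation/demethylation sequence that frees one phenol at a time. C-prenylation, the propargyl ether, detosylation and the prenyl ether follow. The ketone makes the ring A para hydroxyl the most acidic phenol for that last etherification and is then removed.
- Acetylation and a single thermal step then build the ring A C5–C bond and the pyran ring, the only ring made in the route; methanolysis ends the synthesis.
- Stereochemistry: the target has no stereocentre. The cis C3=C4 bond of the chromene is fixed by the ring closure.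

Key step: step 11

Numbering: ring A is counted from its chain-bearing carbon (C1; oxygens on C2 and C4). Ring B before ring closure is counted from its chain-bearing carbon (C1; prenyl on C2, oxygens on C4 and C5); its C3, C4 and C5 become chromene C4a, C8a and C8.

Remark: in step 11 the propargyl ether is assumed to rearrange before the prenyl ether; the opposite order would pass through other intermediates and end at the same product 28.

**Route**

Step 1
Reactants: 1 2-bromo-5-hydroxy-4-methoxybenzaldehyde; 2 Meldrum's acid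
Product: 6 3-(2-bromo-5-hydroxy-4-methoxyphenyl)propanoic acid, via arylidene Meldrum's acid 3 (not isolated), via benzyl Meldrum's acid 4 (not isolated), via benzylmalonic acid 5 (not isolated)
Conditions: HCO2H/Et3N (5:2), 25 → 95 °C; then 2 M HCl, 0 °C
Reagents that add atoms: water, O (released in the condensation and taken up again in the ring opening)
Why: Reductive Knoevenagel sequence in which the condensation product is reduced by hydride transfer from formate and the benzyl Meldrum's acid then opens and decarboxylates on heating; the aryl bromide and the phenol are inert to formate without a transition metal.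

Step 2
Reactants: 6 3-(2-bromo-5-hydroxy-4-methoxyphenyl)propanoic acid; 7 resorcinol
Product: 8 3-(2-bromo-5-hydroxy-4-methoxyphenyl)-1-(2,4-dihydroxyphenyl)propan-1-one
Conditions: BF3·OEt2 (neat), resorcinol (1.5 equiv), 85 °C; then aq NaOAc
Reagents that add atoms: none
Why: Friedel–Crafts C-acylation of resorcinol by a carboxylic acid in BF3·OEt2 occurs at C4 (para to one hydroxyl, ortho to the other) and is the standard entry to 2',4'-dihydroxydihydrochalcones; excess resorcinol should outrun ring closure of the acid to an indanone.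

Step 3
Reactants: 8 3-(2-bromo-5-hydroxy-4-methoxyphenyl)-1-(2,4-dihydroxyphenyl)propan-1-one
Product: 9 4-[3-(2-bromo-4-methoxy-5-tosyloxyphenyl)propanoyl]-3-hydroxyphenyl 4-methylbenzenesulfonate
Conditions: TsCl (2.2 equiv), K2CO3, acetone, 25 °C
Reagents that add atoms: p-toluenesulfonyl chloride, Cc1ccc(S(=O)(=O)Cl)cc1
Why: O-sulfonylation of the two free phenols; the ring A C2 hydroxyl is hydrogen-bonded to the ketone and should stay untouched, as in the selective 4-O-sulfonylation of 2,4-dihydroxyaryl ketones.

Step 4
Reactants: 9 4-[3-(2-bromo-4-methoxy-5-tosyloxyphenyl)propanoyl]-3-hydroxyphenyl 4-methylbenzenesulfonate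
Product: 10 4-[3-(2-bromo-4-hydroxy-5-tosyloxyphenyl)propanoyl]-3-hydroxyphenyl 4-methylbenzenesulfonate
Conditions: BBr3 (4 equiv), CH2Cl2, −78 → 20 °C; then H2O, 0 °C
Reagents that add atoms: none
Why: BBr3 cleavage of the single aryl methyl ether; aryl sulfonates, the aryl bromide and the ketone are inert to BBr3, so the ring B C4 hydroxyl becomes the only phenol that is neither chelated nor sulfonylated.

Step 5
Reactants: 10 4-[3-(2-bromo-4-hydroxy-5-tosyloxyphenyl)propanoyl]-3-hydroxyphenyl 4-methylbenzenesulfonate; 11 tributyl(3-methylbut-2-en-1-yl)stannane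
Product: 12 4-{3-[4-hydroxy-2-(3-methylbut-2-en-1-yl)-5-tosyloxyphenyl]propanoyl}-3-hydroxyphenyl 4-methylbenzenesulfonate
Conditions: Pd(PPh3)4 (5 mol%), DMF (degassed), 95 °C, Ar
Reagents that add atoms: none
Why: Stille coupling of an aryl bromide with a prenylstannane, in which C–C bond formation at the unsubstituted allyl terminus gives the linear prenyl arene; free phenols are tolerated and aryl tosylates do not undergo oxidative addition to Pd(PPh3)4.

Step 6
Reactants: 12 4-{3-[4-hydroxy-2-(3-methylbut-2-en-1-yl)-5-tosyloxyphenyl]propanoyl}-3-hydroxyphenyl 4-methylbenzenesulfonate; 13 3-chloro-3-methylbut-1-yne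
Product: 14 4-{3-[2-(3-methylbut-2-en-1-yl)-4-(2-methylbut-3-yn-2-yloxy)-5-tosyloxyphenyl]propanoyl}-3-hydroxyphenyl 4-methylbenzenesulfonate
Conditions: DBU (1.3 equiv), CuCl2·2H2O (1 mol%), MeCN, 0 °C
Reagents that add atoms: none
Why: Copper-catalysed propargylic substitution of the tertiary chloride by the phenoxide (through a copper acetylide and allenylidene) is the standard route to aryl 1,1-dimethylpropargyl ethers; the chelated hydroxyl is unreactive, the neighbouring tosyl group cannot migrate because in-line attack at sulfur is impossible within a five-membered transition state, and the low temperature keeps intermolecular sulfonyl transfer slow.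

Step 7
Reactants: 14 4-{3-[2-(3-methylbut-2-en-1-yl)-4-(2-methylbut-3-yn-2-yloxy)-5-tosyloxyphenyl]propanoyl}-3-hydroxyphenyl 4-methylbenzenesulfonate
Product: 15 1-(2,4-dihydroxyphenyl)-3-[5-hydroxy-2-(3-methylbut-2-en-1-yl)-4-(2-methylbut-3-yn-2-yloxy)phenyl]propan-1-one
Conditions: KOH (8 equiv), 1,4-dioxane/H2O (3:1), 80 °C, Ar; then aq NH4Cl
Reagents that add atoms: none
Why: Alkaline hydrolysis of aryl sulfonates by hydroxide attack at sulfur; the ethers, alkyne and alkenes are base-stable, 80 °C lies well below the onset of the propargyl ether rearrangement, and the absence of methanol avoids formation of an alkylating methyl sulfonate.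

Step 8
Reactants: 15 1-(2,4-dihydroxyphenyl)-3-[5-hydroxy-2-(3-methylbut-2-en-1-yl)-4-(2-methylbut-3-yn-2-yloxy)phenyl]propan-1-one; 16 prenyl bromide
Product: 17 1-[2-hydroxy-4-(3-methylbut-2-en-1-yloxy)phenyl]-3-[5-hydroxy-2-(3-methylbut-2-en-1-yl)-4-(2-methylbut-3-yn-2-yloxy)phenyl]propan-1-one
Conditions: prenyl bromide (1.05 equiv), K2CO3 (1.1 equiv), acetone, 25 °C
Reagents that add atoms: none
Why: Williamson etherification under acidity control, since the hydroxyl para to the ketone is about two pKa units more acidic than the ring B phenol (which is also flanked by the tertiary ether) and the ring A C2 hydroxyl is chelated, as in the selective 4'-O-alkylation of 2',4'-dihydroxyaryl ketones.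

Step 9
Reactants: 17 1-[2-hydroxy-4-(3-methylbut-2-en-1-yloxy)phenyl]-3-[5-hydroxy-2-(3-methylbut-2-en-1-yl)-4-(2-methylbut-3-yn-2-yloxy)phenyl]propan-1-one
Product: 21 2-{3-[5-hydroxy-2-(3-methylbut-2-en-1-yl)-4-(2-methylbut-3-yn-2-yloxy)phenyl]propyl}-5-(3-methylbut-2-en-1-yloxy)phenol, via bis(ethyl carbonate) 18 (not isolated), via quinone methide 19 (not isolated), via ring B carbonate 20 (not isolated)
Conditions: ClCO2Et (3 equiv), Et3N, THF, 0 °C; filter; NaBH4, THF/H2O, 0 → 20 °C; then 2 M NaOH, 20 °C; aq NH4Cl
Reagents that add atoms: none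
Why: Reductive deoxygenation of an ortho-hydroxyaryl ketone through its ethyl carbonate, in which borohydride reduces the ketone, the benzylic alkoxide takes over the neighbouring carbonate and is expelled to an ortho-quinone methide that a second hydride reduces to the methylene; hydroxide then cleaves the remote ring B carbonate, and none of the ethers, alkenes or the alkyne reacts with NaBH4.

Step 10
Reactants: 21 2-{3-[5-hydroxy-2-(3-methylbut-2-en-1-yl)-4-(2-methylbut-3-yn-2-yloxy)phenyl]propyl}-5-(3-methylbut-2-en-1-yloxy)phenol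
Product: 22 bis-ether diacetate (ring A: C2 acetate and C4 prenyl ether; ring B: C2 prenyl plus C4 1,1-dimethylpropargyl ether plus C5 acetate)
Conditions: Ac2O, pyridine, DMAP (cat.), CH2Cl2, 0 → 20 °C
Reagents that add atoms: acetic anhydride, CC(=O)OC(C)=O
Why: DMAP-catalysed acetylation of both phenols; the acetates mask the phenols during the thermal step and can be removed under mild base that the product tolerates.

Step 11
Reactants: 22 bis-ether diacetate
Product: 28 kazinol K diacetate, via allenyl dienone 23 (not isolated), via allenylphenol 24 (not isolated), via quinone methide 25 (not isolated), via chromene prenyl ether 26 (not isolated), via ring A dienone 27 (not isolated)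
Conditions: PhNEt2 (degassed, 0.05 M), 195 °C, sealed tube, Ar
Reagents that add atoms: none
Why: On ring B the aryl 1,1-dimethylpropargyl ether undergoes a concerted [3,3] shift to C3, the only unsubstituted ortho carbon; allenyl dienone 23 enolises to allenylphenol 24, a 1,5-hydrogen shift gives ortho-quinone methide 25, and a thermal oxa-6π electrocyclisation closes the six-membered pyran ring of chromene 26. On ring A the prenyl ether then shifts [3,3] with allyl inversion to C5, and dienone 27 tautomerises to the phenol that carries the 1,1-dimethylallyl group. Both events are known reaction types that run in the same medium and temperature range: the aromatic Claisen rearrangement of aryl prenyl ethers to ortho-(1,1-dimethylallyl)phenols and the thermal conversion of aryl 1,1-dimethylpropargyl ethers into 2,2-dimethyl-2H-chromenes. No stereocentre is formed, and the chromene C3=C4 double bond is cis by ring constraint. The step needs regioselectivity on ring A: C3 is flanked by the acetoxy- and allyloxy-bearing carbons and resists formation of a quaternary centre, the para carbon C1 is blocked by the chain so a shift there can only revert, and C5 is open; on ring B a shift to the acetoxy-bearing C5 is likewise reversible and unproductive. The weakly basic amine solvent buffers traces of acid that would trigger the abnormal Claisen pathway or ring closure of the new ortho-allylphenol, and any acetyl exchange onto the freed phenol is erased in step 12.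

Step 12
Reactants: 28 kazinol K diacetate
Product: 29 kazinol K
Conditions: K2CO3 (cat.), MeOH (degassed), 20 °C, Ar; then aq NH4Cl
Reagents that add atoms: none
Why: Base-catalysed methanolysis of aryl acetates, which the chromene, the three alkenes and the free phenols should tolerate at room temperature under argon.

**Compound list**

1 | 2-bromo-5-hydroxy-4-methoxybenzaldehyde | COc1cc(Br)c(C=O)cc1O | starting material
2 | Meldrum's acid (2,2-dimethyl-1,3-dioxane-4,6-dione) | CC1(C)OC(=O)CC(=O)O1 | starting material
3 | 5-(2-bromo-5-hydroxy-4-methoxybenzylidene)-2,2-dimethyl-1,3-dioxane-4,6-dione (arylidene Meldrum's acid) | COc1cc(Br)c(C=C2C(=O)OC(C)(C)OC2=O)cc1O | intermediate (not isolated)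
4 | 5-(2-bromo-5-hydroxy-4-methoxybenzyl)-2,2-dimethyl-1,3-dioxane-4,6-dione (benzyl Meldrum's acid) | COc1cc(Br)c(CC2C(=O)OC(C)(C)OC2=O)cc1O | intermediate (not isolated)
5 | 2-(2-bromo-5-hydroxy-4-methoxybenzyl)malonic acid | COc1cc(Br)c(CC(C(=O)O)C(=O)O)cc1O | intermediate (not isolated)
6 | 3-(2-bromo-5-hydroxy-4-methoxyphenyl)propanoic acid | COc1cc(Br)c(CCC(=O)O)cc1O | intermediate
7 | resorcinol | Oc1cccc(O)c1 | starting material
8 | 3-(2-bromo-5-hydroxy-4-methoxyphenyl)-1-(2,4-dihydroxyphenyl)propan-1-one | COc1cc(Br)c(CCC(=O)c2ccc(O)cc2O)cc1O | intermediate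
9 | 4-[3-(2-bromo-4-methoxy-5-tosyloxyphenyl)propanoyl]-3-hydroxyphenyl 4-methylbenzenesulfonate | COc1cc(Br)c(CCC(=O)c2ccc(OS(=O)(=O)c3ccc(C)cc3)cc2O)cc1OS(=O)(=O)c1ccc(C)cc1 | intermediate
10 | 4-[3-(2-bromo-4-hydroxy-5-tosyloxyphenyl)propanoyl]-3-hydroxyphenyl 4-methylbenzenesulfonate | Oc1cc(Br)c(CCC(=O)c2ccc(OS(=O)(=O)c3ccc(C)cc3)cc2O)cc1OS(=O)(=O)c1ccc(C)cc1 | intermediate
11 | tributyl(3-methylbut-2-en-1-yl)stannane | CCCC[Sn](CCCC)(CCCC)CC=C(C)C | starting material
12 | 4-{3-[4-hydroxy-2-(3-methylbut-2-en-1-yl)-5-tosyloxyphenyl]propanoyl}-3-hydroxyphenyl 4-methylbenzenesulfonate | Oc1cc(CC=C(C)C)c(CCC(=O)c2ccc(OS(=O)(=O)c3ccc(C)cc3)cc2O)cc1OS(=O)(=O)c1ccc(C)cc1 | intermediate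
13 | 3-chloro-3-methylbut-1-yne | CC(C)(Cl)C#C | starting material
14 | 4-{3-[2-(3-methylbut-2-en-1-yl)-4-(2-methylbut-3-yn-2-yloxy)-5-tosyloxyphenyl]propanoyl}-3-hydroxyphenyl 4-methylbenzenesulfonate | C#CC(C)(C)Oc1cc(CC=C(C)C)c(CCC(=O)c2ccc(OS(=O)(=O)c3ccc(C)cc3)cc2O)cc1OS(=O)(=O)c1ccc(C)cc1 | intermediate
15 | 1-(2,4-dihydroxyphenyl)-3-[5-hydroxy-2-(3-methylbut-2-en-1-yl)-4-(2-methylbut-3-yn-2-yloxy)phenyl]propan-1-one | C#CC(C)(C)Oc1cc(CC=C(C)C)c(CCC(=O)c2ccc(O)cc2O)cc1O | intermediate
16 | prenyl bromide (1-bromo-3-methylbut-2-ene) | CC(C)=CCBr | starting material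
17 | 1-[2-hydroxy-4-(3-methylbut-2-en-1-yloxy)phenyl]-3-[5-hydroxy-2-(3-methylbut-2-en-1-yl)-4-(2-methylbut-3-yn-2-yloxy)phenyl]propan-1-one | C#CC(C)(C)Oc1cc(CC=C(C)C)c(CCC(=O)c2ccc(OCC=C(C)C)cc2O)cc1O | intermediate
18 | bis(ethyl carbonate) of 17 (ring A C2 and ring B C5 oxygens) | C#CC(C)(C)Oc1cc(CC=C(C)C)c(CCC(=O)c2ccc(OCC=C(C)C)cc2OC(=O)OCC)cc1OC(=O)OCC | intermediate (not isolated)
19 | ortho-quinone methide, 6-(3-arylpropylidene)-3-(prenyloxy)cyclohexa-2,4-dien-1-one with the ring B carbonate in place (alkene geometry not defined) | O=C1C=C(OCC=C(C)C)C=CC1=CCCc1cc(OC(=O)OCC)c(OC(C)(C)C#C)cc1CC=C(C)C | intermediate (not isolated)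
20 | ethyl 5-{3-[2-hydroxy-4-(3-methylbut-2-en-1-yloxy)phenyl]propyl}-4-(3-methylbut-2-en-1-yl)-2-(2-methylbut-3-yn-2-yloxy)phenyl carbonate | CCOC(=O)Oc1cc(CCCc2ccc(OCC=C(C)C)cc2O)c(CC=C(C)C)cc1OC(C)(C)C#C | intermediate (not isolated)
21 | 2-{3-[5-hydroxy-2-(3-methylbut-2-en-1-yl)-4-(2-methylbut-3-yn-2-yloxy)phenyl]propyl}-5-(3-methylbut-2-en-1-yloxy)phenol | C#CC(C)(C)Oc1cc(CC=C(C)C)c(CCCc2ccc(OCC=C(C)C)cc2O)cc1O | intermediate
22 | bis-ether diacetate: 2-{3-[5-acetoxy-2-(3-methylbut-2-en-1-yl)-4-(2-methylbut-3-yn-2-yloxy)phenyl]propyl}-5-(3-methylbut-2-en-1-yloxy)phenyl acetate | CC(C)=CCOc1ccc(CCCc2cc(OC(C)=O)c(OC(C)(C)C#C)cc2CC=C(C)C)c(OC(C)=O)c1 | intermediate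
23 | ring B allenyl dienone (6-allenylcyclohexa-2,4-dienone, racemic at the sp3 ring carbon), ring A prenyl ether intact | CC(C)=CCOc1ccc(CCCC2=C(CC=C(C)C)C(C=C=C(C)C)C(=O)C(OC(C)=O)=C2)c(OC(C)=O)c1 | intermediate (not isolated)
24 | ring B ortho-allenylphenol, ring A prenyl ether intact | CC(C)=CCOc1ccc(CCCc2cc(OC(C)=O)c(O)c(C=C=C(C)C)c2CC=C(C)C)c(OC(C)=O)c1 | intermediate (not isolated)
25 | ring B ortho-quinone methide (exocyclic dienylidene, geometry not defined), ring A prenyl ether intact | CC(C)=CCOc1ccc(CCCC2=C(CC=C(C)C)C(=CC=C(C)C)C(=O)C(OC(C)=O)=C2)c(OC(C)=O)c1 | intermediate (not isolated)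
26 | chromene prenyl ether: 8-acetoxy-2,2-dimethyl-5-prenyl-2H-chromen-6-yl propane bearing the ring A C2 acetate and C4 prenyl ether | CC(C)=CCOc1ccc(CCCc2cc(OC(C)=O)c3OC(C)(C)C=Cc3c2CC=C(C)C)c(OC(C)=O)c1 | intermediate (not isolated)
27 | ring A ortho-dienone (6-(2-methylbut-3-en-2-yl)cyclohexa-2,4-dienone, racemic at the sp3 ring carbon) with the chromene formed | C=CC(C)(C)C1C=C(CCCc2cc(OC(C)=O)c3OC(C)(C)C=Cc3c2CC=C(C)C)C(OC(C)=O)=CC1=O | intermediate (not isolated)
28 | kazinol K diacetate (ring A C2 acetate, chromene C8 acetate) | C=CC(C)(C)c1cc(CCCc2cc(OC(C)=O)c3OC(C)(C)C=Cc3c2CC=C(C)C)c(OC(C)=O)cc1O | intermediate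
29 | kazinol K | C=CC(C)(C)c1cc(CCCc2cc(O)c3c(c2CC=C(C)C)C=CC(C)(C)O3)c(O)cc1O | target

**Step count and risks**

Total: 12 steps. Longest linear sequence: 12 steps (1 → 29); all other inputs are purchased reagents.

Steps most likely to fail:

1. Step 11. The prenyl group may shift to ring A C3 instead of C5, or the newly formed ortho-allylphenol may rearrange further or cyclise onto its oxygen on prolonged heating. The fallback sets out from diol 21. Silylation of both phenols (TBSCl, imidazole, DMF) would give the bis(tert-butyldimethylsilyl) ether F1, in which the ring A C2 substituent is bulkier and electron-donating and so should steer the shift further away from C3. The same double rearrangement in N,N-diethylaniline would give kazinol K bis(tert-butyldimethylsilyl) ether F2. TBAF buffered with AcOH in THF would then release the phenols, and the route is rejoined at 29.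

2. Step 5. The allyl unit may be transferred through its substituted terminus, giving the branched isomer, or oxidative addition into the electron-rich, ortho-substituted aryl bromide may be slow enough for reduction of the C–Br bond to compete. The fallback sets out from bromide 10. Stille coupling with allyltributylstannane (Pd(PPh3)4, DMF) would give the allyl arene F3. Cross-metathesis with excess 2-methylbut-2-ene and the second-generation Grubbs catalyst in CH2Cl2 would then exchange the terminal methylene for an isopropylidene group, and the route is rejoined at 12.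

3. Step 9. The benzylic alkoxide may fail to take over the carbonate so that reduction stalls at the benzylic alcohol, or the quinone methide may be trapped by water or oligomerise before hydride arrives. The fallback sets out from ketone 17. Condensation with p-toluenesulfonyl hydrazide (EtOH, 60 °C) would give the tosylhydrazone F4. Reduction with catecholborane in CHCl3 at 0 °C, followed by NaOAc·3H2O at reflux, proceeds by hydroboration of the C=N bond, loss of sulfinate and extrusion of N2. This delivers the methylene without any carbonate, and the route is rejoined at 21.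

Further compounds
F1 | step 11 | bis(tert-butyldimethylsilyl) ether of diol 21 | CC(C)=CCOc1ccc(CCCc2cc(O[Si](C)(C)C(C)(C)C)c(OC(C)(C)C#C)cc2CC=C(C)C)c(O[Si](C)(C)C(C)(C)C)c1
F2 | step 11 | kazinol K bis(tert-butyldimethylsilyl) ether (ring A C2 and chromene C8 oxygens) | C=CC(C)(C)c1cc(CCCc2cc(O[Si](C)(C)C(C)(C)C)c3OC(C)(C)C=Cc3c2CC=C(C)C)c(O[Si](C)(C)C(C)(C)C)cc1O
F3 | step 5 | 4-[3-(2-allyl-4-hydroxy-5-tosyloxyphenyl)propanoyl]-3-hydroxyphenyl 4-methylbenzenesulfonate | Oc1cc(CC=C)c(CCC(=O)c2ccc(OS(=O)(=O)c3ccc(C)cc3)cc2O)cc1OS(=O)(=O)c1ccc(C)cc1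
F4 | step 9 | p-toluenesulfonylhydrazone of ketone 17 | C#CC(C)(C)Oc1cc(CC=C(C)C)c(CCC(=NNS(=O)(=O)c2ccc(C)cc2)c2ccc(OCC=C(C)C)cc2O)cc1O
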